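The target is a formal dimer of one 2-methylchromone. Everything rests on cutting O1–C2 of the chromanone ring: C2 is the β-carbon of the C4 ketone, so this ring is the closed form of a 2'-hydroxyaryl enone that carries the intact chromone ring on its methylene arm. This open dimer should arise in one operation from two molecules of a protected 5-acetonyl-7-hydroxy-2-methylchromone (vinylogous Michael addition, then E1cB opening of the pyranone). The key step closes the ring again by a catalytic enantioselective oxa-Michael addition of the phenol oxygen to C2, which forms O1–C2 and sets the only stereocentre, (R), from a mixture of interconverting alkene tautomers.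

Key step: step 5

Remark: noreugenin (1) is a catalogued natural product and is taken as purchasable; 8 is expected to be an equilibrating mixture of tautomers and alkene isomers and is written as its (E)-alkenylchromone form.

Step 1
Reactants: 1 noreugenin (5,7-dihydroxy-2-methyl-4H-chromen-4-one)
Product: 2 5-hydroxy-7-(methoxymethoxy)-2-methyl-4H-chromen-4-one
Conditions: MOMCl (1.1 equiv), i-Pr2NEt, DMF, 0 °C
Reagents that add atoms: chloromethyl methyl ether, COCCl
Why: Williamson-type O-alkylation: the 5-OH is tied up in a hydrogen bond to the C4 carbonyl and is far less acidic and nucleophilic than the 7-OH, so one equivalent of MOMCl should protect only O7.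

Step 2
Reactants: 2 5-hydroxy-7-(methoxymethoxy)-2-methyl-4H-chromen-4-one
Product: 3 7-(methoxymethoxy)-2-methyl-4-oxo-4H-chromen-5-yl trifluoromethanesulfonate
Conditions: Tf2O, pyridine, CH2Cl2, 0 °C
Reagents that add atoms: trifluoromethanesulfonic anhydride, O=S(=O)(OS(=O)(=O)C(F)(F)F)C(F)(F)F
Why: O-Sulfonylation of the remaining chelated phenol with triflic anhydride should give the aryl triflate for cross-coupling, and the pyridine buffer keeps the MOM acetal intact.

Step 3
Reactants: 3 7-(methoxymethoxy)-2-methyl-4-oxo-4H-chromen-5-yl trifluoromethanesulfonate and 4 2-(bromomethyl)-2-methyl-1,3-dioxolane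
Product: 6 7-(methoxymethoxy)-2-methyl-5-[(2-methyl-1,3-dioxolan-2-yl)methyl]-4H-chromen-4-one, via alkylzinc bromide 5 (not isolated)
Conditions: 4, Zn dust, LiCl, THF, 50 °C; then 3, Pd(OAc)2/SPhos (cat.), THF, 50 °C
Reagents that add atoms: none
Why: Negishi cross-coupling of an aryl triflate with a primary alkylzinc halide: the zinc reagent, formed by LiCl-assisted zinc insertion, has no β-hydrogen and belongs to the class of stable dioxolanylmethylzinc halides, and it attacks neither the chromone carbonyl nor the acidic 2-methyl group.

Step 4
Reactants: 6 7-(methoxymethoxy)-2-methyl-5-[(2-methyl-1,3-dioxolan-2-yl)methyl]-4H-chromen-4-one (two molecules)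
Product: 8 2-[(1E)-4-{2-hydroxy-4-(methoxymethoxy)-6-[(2-methyl-1,3-dioxolan-2-yl)methyl]phenyl}-2-methyl-4-oxobut-1-en-1-yl]-7-(methoxymethoxy)-5-[(2-methyl-1,3-dioxolan-2-yl)methyl]-4H-chromen-4-one, via dipotassium dianion 7 (not isolated)
Conditions: KHMDS (1.0 equiv per 6, slow addition), THF, −40 to 0 °C; inverse quench into AcOH/THF, −78 °C
Reagents that add atoms: none
Why: Base-induced dimerisation by vinylogous Michael addition: the dienolate formed at the 2-methyl group adds through its exocyclic carbon to C2 of a second, still neutral chromone (the known mode of attack of carbanions on chromones), the adduct enolate expels the aryloxide from C2 by E1cB, and the very acidic methylene of the resulting enone is deprotonated to the phenoxide/oxonol dianion 7, a thermodynamic sink that has no electrophilic carbon left and therefore should stay open until the cold inverse quench delivers neutral 8.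

Step 5
Reactants: 8 2-[(1E)-4-{2-hydroxy-4-(methoxymethoxy)-6-[(2-methyl-1,3-dioxolan-2-yl)methyl]phenyl}-2-methyl-4-oxobut-1-en-1-yl]-7-(methoxymethoxy)-5-[(2-methyl-1,3-dioxolan-2-yl)methyl]-4H-chromen-4-one
Product: 9 (2R)-7-(methoxymethoxy)-2-{[7-(methoxymethoxy)-5-[(2-methyl-1,3-dioxolan-2-yl)methyl]-4-oxo-4H-chromen-2-yl]methyl}-2-methyl-5-[(2-methyl-1,3-dioxolan-2-yl)methyl]-2,3-dihydro-4H-chromen-4-one
Conditions: quinine-derived 3,5-bis(trifluoromethyl)anilino squaramide (10 mol%), toluene, −20 °C
Reagents that add atoms: none
Why: The quinuclidine nitrogen of the catalyst reversibly deprotonates 8 to a hydrogen-bonded oxonol ion pair, through which the alkenylchromone form, the aryl enone form and their E/Z isomers interconvert; from the aryl enone form the phenol oxygen, activated by the amine as a general base, adds to the methyl-bearing carbon (the β-carbon of the C4 ketone) while the squaramide N–H bonds bind the ketone oxygen, and protonation at C3 completes the intramolecular oxa-Michael addition that forms O1–C2. The closest known reaction type is the cinchona-squaramide- or thiourea-catalysed enantioselective cyclisation of 2'-hydroxyaryl enones to chroman-4-ones, the asymmetric form of the ring closure of the Kabbe chromanone synthesis. The dihydropyranone ring closes in the 6-endo-trig mode. C2, the only stereocentre, is set under catalyst control: in the bound ion pair the bulky chromonylmethyl arm should point away from the aryl wall of the squaramide and the methyl group towards it, which exposes one face of the alkene to the phenol oxygen and is expected to give (R) with the quinine-derived catalyst, the quinidine-derived pseudo-enantiomer being held ready if the sense proves opposite. The step needs the catalysed closure to outrun the uncatalysed one and the product not to reopen: the hydrogen bond from the phenol to the ketone makes neutral 8 slow to cyclise on its own, and the chromanone 9 has lost the acidic oxonol methylene, so the weak amine base should not start its E1cB opening at −20 °C. Regiochemistry is not in doubt, since attack of the same oxygen on C2 of the chromone ring would need an eight-membered ring.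

Step 6
Reactants: 9 (2R)-7-(methoxymethoxy)-2-{[7-(methoxymethoxy)-5-[(2-methyl-1,3-dioxolan-2-yl)methyl]-4-oxo-4H-chromen-2-yl]methyl}-2-methyl-5-[(2-methyl-1,3-dioxolan-2-yl)methyl]-2,3-dihydro-4H-chromen-4-one
Product: 10 (2R)-7-hydroxy-2-{[7-hydroxy-4-oxo-5-(2-oxopropyl)-4H-chromen-2-yl]methyl}-2-methyl-5-(2-oxopropyl)-2,3-dihydro-4H-chromen-4-one
Conditions: 3 M aq. HCl, THF, 40 °C
Reagents that add atoms: water, O
Why: Acid-catalysed acetal hydrolysis should remove the two MOM ethers and the two dioxolanes in one operation, and the C2 stereocentre should survive because reopening of a 2,2-dialkylchroman-4-one is a base-induced E1cB process that dilute acid at 40 °C does not promote.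

Compound list
1 | noreugenin, 5,7-dihydroxy-2-methyl-4H-chromen-4-one | Cc1cc(=O)c2c(O)cc(O)cc2o1 | starting material
2 | 5-hydroxy-7-(methoxymethoxy)-2-methyl-4H-chromen-4-one | Cc1cc(=O)c2c(O)cc(OCOC)cc2o1 | intermediate
3 | 7-(methoxymethoxy)-2-methyl-4-oxo-4H-chromen-5-yl trifluoromethanesulfonate | Cc1cc(=O)c2c(OS(=O)(=O)C(F)(F)F)cc(OCOC)cc2o1 | intermediate
4 | 2-(bromomethyl)-2-methyl-1,3-dioxolane | CC1(CBr)OCCO1 | starting material
5 | [(2-methyl-1,3-dioxolan-2-yl)methyl]zinc bromide, formed in the flask | CC1(C[Zn]Br)OCCO1 | intermediate
6 | 7-(methoxymethoxy)-2-methyl-5-[(2-methyl-1,3-dioxolan-2-yl)methyl]-4H-chromen-4-one | Cc1cc(=O)c2c(CC3(C)OCCO3)cc(OCOC)cc2o1 | intermediate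
7 | dipotassium phenoxide/oxonol dianion of 8, formed in the flask | [K+].[K+].COCOc1cc([O-])c(C([O-])=CC(C)=Cc2cc(=O)c3c(CC4(C)OCCO4)cc(OCOC)cc3o2)c(CC2(C)OCCO2)c1 | intermediate
8 | open dimer, 2-[(1E)-4-{2-hydroxy-4-(methoxymethoxy)-6-[(2-methyl-1,3-dioxolan-2-yl)methyl]phenyl}-2-methyl-4-oxobut-1-en-1-yl]-7-(methoxymethoxy)-5-[(2-methyl-1,3-dioxolan-2-yl)methyl]-4H-chromen-4-one | COCOc1cc(O)c(C(=O)C/C(C)=C/c2cc(=O)c3c(CC4(C)OCCO4)cc(OCOC)cc3o2)c(CC2(C)OCCO2)c1 | intermediate
9 | (2R)-7-(methoxymethoxy)-2-{[7-(methoxymethoxy)-5-[(2-methyl-1,3-dioxolan-2-yl)methyl]-4-oxo-4H-chromen-2-yl]methyl}-2-methyl-5-[(2-methyl-1,3-dioxolan-2-yl)methyl]-2,3-dihydro-4H-chromen-4-one | CC1(Cc2cc(OCOC)cc3c2C(=O)C[C@@](C)(Cc2cc(=O)c4c(CC5(C)OCCO5)cc(OCOC)cc4o2)O3)OCCO1 | intermediate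
10 | CNP0319595.1, (2R)-7-hydroxy-2-{[7-hydroxy-4-oxo-5-(2-oxopropyl)-4H-chromen-2-yl]methyl}-2-methyl-5-(2-oxopropyl)-2,3-dihydro-4H-chromen-4-one | CC(=O)Cc1cc(O)cc2c1C(=O)C[C@@](C)(Cc1cc(=O)c3c(CC(C)=O)cc(O)cc3o1)O2 | target

Total step count: 6
Longest linear sequence: 6 steps (1 → 2 → 3 → 6 → 8 → 9 → 10; bromide 4 is bought and enters in step 3)

Steps most likely to fail

Step 4. The dienolate may add too slowly to the hindered, alkoxy-deactivated C2 of the second chromone, or add reversibly at C4, so that unchanged 6 or oligomers result; part of the material may also close without induction during the quench. The fallback sets out from 6 and makes the C–C bond under Lewis-acid activation instead of anionic conditions. TBSOTf and 2,6-lutidine in CH2Cl2 at −78 to −20 °C should turn one molecule of 6 into its 4-silyloxybenzopyrylium ion and a second into the exocyclic silyl dienol ether; their Mukaiyama–Michael union (the known silyl-triflate-promoted conjugate addition of silyl enol ethers to chromones) should give, after bicarbonate work-up, the racemic chromanone tert-butyldimethylsilyl enol ether F1. Potassium tert-butoxide (2.5 equiv) in THF at −40 °C should cleave the silyl enol ether of F1, the liberated enolate should open by E1cB to dianion 7, and the inverse acetic acid quench of step 4 brings the route back at 8.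

Step 5. Facial selectivity may be poor, because the alkene isomers and tautomers of 8 interconvert faster than they cyclise and the catalyst may not tell the methyl group from the chromonylmethyl arm well enough; reversible ring opening could also erode the enantiomeric purity with time. The fallback sets out from 8 and replaces asymmetric catalysis by resolution with recycling. Triethylamine (20 mol%) in CH2Cl2 at room temperature should close the ring without induction to the racemic chromanone F2. Preparative HPLC on a chiral stationary phase should separate 9 from the (S)-enantiomer F3. F3 is opened again to 8 with KHMDS (2.1 equiv, THF, −40 °C, inverse acetic acid quench through dianion 7) and cyclised once more, so that the material converges on the wanted enantiomer; the fallback comes back to the route at 9.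

Step 3. Zinc insertion into the neopentyl-type bromide may be slow, and β-alkoxide elimination with fragmentation of the dioxolane, in the organozinc or in the alkylpalladium intermediate, may compete with coupling and leave reduced or unchanged triflate. The fallback sets out from 3 and builds the side chain in three known operations. Stille coupling with allyltributylstannane (Pd(PPh3)4, LiCl, dioxane, 100 °C) should give the 5-allylchromone F4. Wacker oxidation (PdCl2, CuCl, O2, DMF/H2O, room temperature) should give the 5-(2-oxopropyl)chromone F5. Ketalisation with 1,2-bis(trimethylsilyloxy)ethane and catalytic TMSOTf (CH2Cl2, −78 °C), conditions under which the aryl MOM ether is expected to survive, comes back to the route at 6.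

Further compounds
F1 | step 4 | racemic 4-[(tert-butyldimethylsilyl)oxy]-2H-chromene, the silyl enol ether of racemic 9 | CC1(Cc2cc(=O)c3c(CC4(C)OCCO4)cc(OCOC)cc3o2)C=C(O[Si](C)(C)C(C)(C)C)c2c(CC3(C)OCCO3)cc(OCOC)cc2O1
F2 | step 5 | racemic 9 | CC1(Cc2cc(OCOC)cc3c2C(=O)CC(C)(Cc2cc(=O)c4c(CC5(C)OCCO5)cc(OCOC)cc4o2)O3)OCCO1
F3 | step 5 | (2S)-enantiomer of 9 | CC1(Cc2cc(OCOC)cc3c2C(=O)C[C@](C)(Cc2cc(=O)c4c(CC5(C)OCCO5)cc(OCOC)cc4o2)O3)OCCO1
F4 | step 3 | 7-(methoxymethoxy)-2-methyl-5-(prop-2-en-1-yl)-4H-chromen-4-one | C=CCc1cc(OCOC)cc2oc(C)cc(=O)c12
F5 | step 3 | 7-(methoxymethoxy)-2-methyl-5-(2-oxopropyl)-4H-chromen-4-one | CC(=O)Cc1cc(OCOC)cc2oc(C)cc(=O)c12
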